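**Plan**

Retrosynthesis: after global O-debenzylation, each ent-fisetinidol unit is cut the same way, unit D first, then A, then B: the C2–C1′ bond (ring B as an aryltrifluoroborate), the pyran ring at C3–C4 and O1–C2 (back to an o-hydroxybenzhydrol and benzyloxyacetaldehyde), and the carbinol–aryl bond that is the later interflavanyl bond (aryllithium plus a salicylaldehyde).
Forward: (+)-catechin is benzylated and brominated at C8; unit B is built there from a 5-bromosalicylaldehyde, unit A on that bromine handle (C6 of unit B), and unit D after bromination at C6 of the catechin ring, so the pyran rings arise in the order B, A, D, each followed by C2 arylation; hydrogenolysis ends the route.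
Enabling feature: in every upper unit C4 is a doubly benzylic carbon ortho to the phenolic oxygen O1 (on C8a) of a resorcinol-type ring A and activated through C4a by the para oxygen O7; loss of water from the carbinol gives the o-quinone methide O1=C8a–C4a=C4, a 1-oxadiene that takes up the enol C3=C2.
Stereochemistry: C2 and C3 of the catechin unit come from the chiral pool; C3 and C4 of each upper unit (3R, 3,4-cis = 4α, aryl cis to O3 and trans to the 2-aryl group) are set by the chiral phosphoric acid in the annulation; C2 (2S, 2,3-trans) by attack of the aryl nucleophile on the oxocarbenium ion anti to the cis C3/C4 substituents.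
Helpers: benzyl ethers (which also keep O5 and O7 of catechin from closing a ring), two bromine handles, the carbinol and lactol hydroxyl groups; all leave in the lithiation, annulation, arylation or final hydrogenolysis.

Key step: step 14

Assumption: the phosphoric acid enantiomer used in steps 6, 10 and 14 is the one that gives the (3R,4S) cis-lactols.

**Route**

Step 1
Reactants: 1 (+)-catechin
Product: 2 3,5,7,3′,4′-penta-O-benzyl-(+)-catechin
Conditions: BnBr (6.5 equiv), NaH (6.2 equiv), DMF, −20 °C → rt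
Reagents that add atoms: benzyl bromide, BrCc1ccccc1
Why: Williamson etherification of the four phenols and the C3 alcohol, run cold so that the base does not open the pyran ring, leaves C2 and C3 untouched.

Step 2
Reactants: 2 penta-O-benzylcatechin
Product: 3 8-bromo-3,5,7,3′,4′-penta-O-benzyl-(+)-catechin
Conditions: NBS (1.0 equiv), CH2Cl2, −78 → 0 °C
Reagents that add atoms: N-bromosuccinimide, O=C1CCC(=O)N1Br
Why: Electrophilic aromatic bromination goes to C8, the most nucleophilic position of 5,7-di-O-benzylated flavan-3-ols.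

Step 3
Reactants: 4 4-(benzyloxy)-2-hydroxybenzaldehyde
Product: 5 5-bromo-4-(benzyloxy)-2-hydroxybenzaldehyde
Conditions: NBS (1.05 equiv), MeCN, 0 °C → rt
Reagents that add atoms: N-bromosuccinimide, O=C1CCC(=O)N1Br
Why: Electrophilic bromination para to the free phenol puts the handle on the carbon that becomes C6 of unit B, where unit A is attached later.

Step 4
Reactants: 6 [3,4-bis(benzyloxy)phenyl]boronic acid
Product: 7 potassium [3,4-bis(benzyloxy)phenyl]trifluoroborate
Conditions: KHF2 (aq., 4 equiv), MeOH, rt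
Reagents that add atoms: potassium hydrogen difluoride (KHF2), [K+].[F-].F
Why: Standard conversion of a boronic acid into its bench-stable trifluoroborate salt, the ring B donor for steps 7, 11 and 15.

Step 5
Reactants: 3 8-bromo-penta-O-benzylcatechin; 5 5-bromo-4-(benzyloxy)-2-hydroxybenzaldehyde
Product: 10 carbinol B [5-bromo-4-(benzyloxy)-2-hydroxyphenyl](3,5,7,3′,4′-penta-O-benzylcatechin-8-yl)methanol (both carbinol epimers), via aryllithium 8 (not isolated), via sodium phenolate 9 (not isolated)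
Conditions: 3, n-BuLi, THF, −78 °C; then 9 (from 5, NaH, THF, 0 °C), −78 → −30 °C; H2O
Reagents that add atoms: none
Why: Bromine–lithium exchange and 1,2-addition of the aryllithium to the aldehyde, whose phenol is masked as the sodium salt, forms the future C4–C8 interflavanyl bond; the carbinol centre need not be controlled because it becomes the planar methide carbon in step 6.

Step 6
Reactants: 10 carbinol B; 11 2-(benzyloxy)acetaldehyde
Product: 13 lactol B (3R,4S)-3,7-bis(benzyloxy)-6-bromo-4-(penta-O-benzylcatechin-8-yl)chroman-2-ol (3,4-cis; both anomers), via o-quinone methide 12 (not isolated)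
Conditions: 3,3′-bis(2,4,6-triisopropylphenyl)-1,1′-binaphthyl-2,2′-diyl hydrogen phosphate (10 mol %, its enantiomer chosen for the 3R,4S lactol), 11 (3 equiv), 4 Å MS, CHCl3, 0 °C → rt
Reagents that add atoms: none
Why: Chiral phosphoric acid-catalysed dehydration to the o-quinone methide and formal [4+2] addition of the enol of 11 (the reaction type of step 14) should close the pyran ring of unit B and set C4 and C3 cis under catalyst control.

Step 7
Reactants: 13 lactol B; 7 potassium [3,4-bis(benzyloxy)phenyl]trifluoroborate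
Product: 14 dimer bromide 6-bromo-3,7,3′,4′-tetra-O-benzyl-ent-fisetinidol-(4α→8)-3,5,7,3′,4′-penta-O-benzylcatechin (upper unit 2S,3R,4S; 2,3-trans-3,4-cis)
Conditions: 7 (3 equiv), BF3·OEt2 (4 equiv), MeCN/CH2Cl2, −40 → 0 °C
Reagents that add atoms: none
Why: Lewis acid-mediated ipso aryl transfer from the trifluoroborate to the C2 oxocarbenium ion of the lactol (C-glycosylation-type arylation of a cyclic hemiacetal) should occur anti to the cis C3-benzyloxy and C4-aryl groups, which sets C2 as 2S (2,3-trans) and fixes the 3′,4′-dioxygenation.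

Step 8
Reactants: 4 4-(benzyloxy)-2-hydroxybenzaldehyde
Product: 15 sodium 5-(benzyloxy)-2-formylphenolate
Conditions: NaH (1.0 equiv), THF, 0 °C → rt; evaporate, dry in vacuo; one batch, kept under Ar for steps 9 and 13
Reagents that add atoms: sodium hydride (NaH), [Na+].[H-]
Why: Irreversible acid–base reaction of the acidic, chelated phenol with hydride (phenolate formation) gives the isolable sodium salicylaldehydate, in which the phenol is masked against organolithium reagents while the formyl group stays free.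

Step 9
Reactants: 14 dimer bromide; 15 sodium 5-(benzyloxy)-2-formylphenolate
Product: 17 carbinol A (14 with CH(OH)[4-(benzyloxy)-2-hydroxyphenyl] in place of Br at C6 of the upper unit; both carbinol epimers), via aryllithium 16 (not isolated)
Conditions: 14, n-BuLi, THF, −78 °C; then 15 (2 equiv, THF suspension), −78 → −30 °C; H2O
Reagents that add atoms: none
Why: Bromine–lithium exchange at C6 of unit B (ortho to O7) and carbonyl addition place the future C4–C6 interflavanyl bond regiospecifically, which electrophilic substitution could not do in the presence of the free C6 of the catechin ring.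

Step 10
Reactants: 17 carbinol A; 11 2-(benzyloxy)acetaldehyde
Product: 19 lactol A (top unit a (3R)-3,7-bis(benzyloxy)-3,4-cis-chroman-2-ol joined through C4 to C6 of the middle unit; both anomers), via o-quinone methide 18 (not isolated)
Conditions: 3,3′-bis(2,4,6-triisopropylphenyl)-1,1′-binaphthyl-2,2′-diyl hydrogen phosphate (10 mol %, its enantiomer chosen for the 3R,4S lactol), 11 (3 equiv), 4 Å MS, CHCl3, 0 °C → rt
Reagents that add atoms: none
Why: The same phosphoric acid-catalysed o-quinone methide/enol [4+2] annulation as in step 6 should close the pyran ring of unit A with C3 and C4 cis and in the same absolute sense.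

Step 11
Reactants: 19 lactol A; 7 potassium [3,4-bis(benzyloxy)phenyl]trifluoroborate
Product: 20 trimer 3,7,3′,4′-tetra-O-benzyl-ent-fisetinidol-(4α→6)-3,7,3′,4′-tetra-O-benzyl-ent-fisetinidol-(4α→8)-3,5,7,3′,4′-penta-O-benzylcatechin
Conditions: 7 (3 equiv), BF3·OEt2 (4 equiv), MeCN/CH2Cl2, −40 → 0 °C
Reagents that add atoms: none
Why: Oxocarbenium arylation with the trifluoroborate as in step 7 should deliver ring B of unit A anti to the cis C3/C4 substituents (2S, 2,3-trans).

Step 12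
Reactants: 20 trimer
Product: 21 6-bromo trimer (Br at C6 of the catechin unit of 20)
Conditions: NBS (1.05 equiv), CH2Cl2, −40 → 0 °C
Reagents that add atoms: N-bromosuccinimide, O=C1CCC(=O)N1Br
Why: Electrophilic aromatic bromination should go to C6 of the catechin unit, the only free position on a phloroglucinol-type ring and so the most nucleophilic aromatic carbon of 20.

Step 13
Reactants: 21 6-bromo trimer; 15 sodium 5-(benzyloxy)-2-formylphenolate
Product: 23 carbinol D (20 carrying CH(OH)[4-(benzyloxy)-2-hydroxyphenyl] at C6 of the catechin unit; both carbinol epimers), via aryllithium 22 (not isolated)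
Conditions: 21, n-BuLi, THF, −78 °C; then 15 (3 equiv, THF suspension), −78 → −30 °C; H2O
Reagents that add atoms: none
Why: Bromine–lithium exchange gives a 2,6-dialkoxyaryllithium that adds to the aldehyde (carbonyl addition) and forms the future C4–C6 bond of unit D, the carbinol centre again being of no consequence.

Step 14
Reactants: 23 carbinol D; 11 2-(benzyloxy)acetaldehyde
Product: 25 lactol D (20 carrying at C6 of the catechin unit a (3R,4S)-3,7-bis(benzyloxy)-2-hydroxychroman-4-yl group; 3,4-cis; both anomers), via o-quinone methide 24 (not isolated)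
Conditions: 3,3′-bis(2,4,6-triisopropylphenyl)-1,1′-binaphthyl-2,2′-diyl hydrogen phosphate (10 mol %, its enantiomer chosen for the 3R,4S lactol), 11 (3 equiv), 4 Å MS, CHCl3, 0 °C → rt
Reagents that add atoms: none
Why: The phosphoric acid ionises the doubly benzylic carbinol of 23 (ortho to the free phenol of ring A of unit D, para-activated by O7) to the (E)-o-quinone methide 24 (O1=C8a–C4a=C4), which stays hydrogen-bonded to the catalyst while the phosphoryl oxygen binds the (Z)-enol of 11; C3 of the enol then adds to C4 and the phenolic oxygen closes onto C2. The closest known reaction type is the chiral phosphoric acid-catalysed formal [4+2] addition of enolisable aldehydes to o-quinone methides generated from o-hydroxybenzhydrols, which gives cis-3,4-disubstituted chroman-2-ols. The pyran ring closes in a hetero-Diels–Alder-like manner, by C3–C4 bond formation and 6-exo-trig hemiacetalisation (O1–C2), and no ring is formed after it. C4 (S) is set by the catalyst-controlled face of the methide carbon and C3 (R) by the catalyst-bound face of the enol; their cis relation follows from the endo arrangement of the Z-enol, in which the benzyloxy group is cis to the enol oxygen and so lies under the heterodiene, while C2 stays an anomeric mixture until step 15. The step needs chemoselective ring closure and catalyst control over substrate control: only O1 is a free phenol (O5 and O7 of the catechin unit are benzylated, so no pyran ring can form on that side), the catechin ring has no free nuclear position left for self-alkylation, and the stereocentres of the trimer are remote from C4.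

Step 15
Reactants: 25 lactol D; 7 potassium [3,4-bis(benzyloxy)phenyl]trifluoroborate
Product: 26 heptadeca-O-benzyl tetramer (per-O-benzyl ether of the target)
Conditions: 7 (3 equiv), BF3·OEt2 (4 equiv), MeCN/CH2Cl2, −40 → 0 °C
Reagents that add atoms: none
Why: Oxocarbenium arylation by ipso aryl transfer from the trifluoroborate, as in steps 7 and 11, should bring ring B of unit D in anti to the cis C3-benzyloxy and C4-aryl groups (2S, 2,3-trans-3,4-cis), with the O1–C2 bond made in step 14 kept throughout.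

Step 16
Reactants: 26 heptadeca-O-benzyl tetramer
Product: 27 ent-fisetinidol-(4α→6)-ent-fisetinidol-(4α→8)-catechin-(6→4α)-ent-fisetinidol (target)
Conditions: H2 (1 atm), Pd(OH)2/C, THF/MeOH/H2O, rt
Reagents that add atoms: none
Why: Hydrogenolysis of all seventeen benzyl ethers (aryl and secondary alkyl) under neutral conditions should leave the C4–aryl bonds, the C2–O1 bonds and every stereocentre intact.

**Compound list**

1 | (+)-catechin, (2R,3S)-2-(3,4-dihydroxyphenyl)chromane-3,5,7-triol | Oc1cc(O)c2c(c1)O[C@H](c1ccc(O)c(O)c1)[C@@H](O)C2 | starting material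
2 | 3,5,7,3′,4′-penta-O-benzyl-(+)-catechin | c1c(OCc7ccccc7)cc(OCc7ccccc7)c2c1O[C@H](c1ccc(OCc7ccccc7)c(OCc7ccccc7)c1)[C@@H](OCc7ccccc7)C2 | intermediate
3 | 8-bromo-3,5,7,3′,4′-penta-O-benzyl-(+)-catechin | Brc1c(OCc7ccccc7)cc(OCc7ccccc7)c2c1O[C@H](c1ccc(OCc7ccccc7)c(OCc7ccccc7)c1)[C@@H](OCc7ccccc7)C2 | intermediate
4 | 4-(benzyloxy)-2-hydroxybenzaldehyde | O=Cc1ccc(OCc2ccccc2)cc1O | starting material
5 | 5-bromo-4-(benzyloxy)-2-hydroxybenzaldehyde | O=Cc1cc(Br)c(OCc2ccccc2)cc1O | intermediate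
6 | [3,4-bis(benzyloxy)phenyl]boronic acid | OB(O)c1ccc(OCc2ccccc2)c(OCc2ccccc2)c1 | starting material
7 | potassium [3,4-bis(benzyloxy)phenyl]trifluoroborate | [K+].F[B-](F)(F)c1ccc(OCc2ccccc2)c(OCc2ccccc2)c1 | intermediate
8 | 8-lithio-3,5,7,3′,4′-penta-O-benzylcatechin (aryllithium from 3) | [Li]c1c(OCc7ccccc7)cc(OCc7ccccc7)c2c1O[C@H](c1ccc(OCc7ccccc7)c(OCc7ccccc7)c1)[C@@H](OCc7ccccc7)C2 | intermediate
9 | sodium 5-(benzyloxy)-4-bromo-2-formylphenolate | [Na+].[O-]c1cc(OCc2ccccc2)c(Br)cc1C=O | intermediate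
10 | carbinol B, [5-bromo-4-(benzyloxy)-2-hydroxyphenyl](penta-O-benzylcatechin-8-yl)methanol; both epimers at the carbinol carbon | OC(c1cc(Br)c(OCc7ccccc7)cc1O)c1c(OCc7ccccc7)cc(OCc7ccccc7)c2c1O[C@H](c1ccc(OCc7ccccc7)c(OCc7ccccc7)c1)[C@@H](OCc7ccccc7)C2 | intermediate
11 | 2-(benzyloxy)acetaldehyde | O=CCOCc1ccccc1 | starting material
12 | o-quinone methide B, (6E)-3-(benzyloxy)-4-bromo-6-[(penta-O-benzylcatechin-8-yl)methylidene]cyclohexa-2,4-dien-1-one | O=C1C=C(OCc7ccccc7)C(Br)=C/C1=C\c1c(OCc7ccccc7)cc(OCc7ccccc7)c2c1O[C@H](c1ccc(OCc7ccccc7)c(OCc7ccccc7)c1)[C@@H](OCc7ccccc7)C2 | intermediate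
13 | lactol B, (3R,4S)-3,7-bis(benzyloxy)-6-bromo-4-(penta-O-benzylcatechin-8-yl)chroman-2-ol; 3,4-cis; both anomers at C2 | Brc1cc2c(cc1OCc7ccccc7)OC(O)[C@H](OCc7ccccc7)[C@@H]2c1c(OCc7ccccc7)cc(OCc7ccccc7)c2c1O[C@H](c1ccc(OCc7ccccc7)c(OCc7ccccc7)c1)[C@@H](OCc7ccccc7)C2 | intermediate
14 | dimer bromide, 6-bromo-3,7,3′,4′-tetra-O-benzyl-ent-fisetinidol-(4α→8)-3,5,7,3′,4′-penta-O-benzylcatechin | Brc1cc2c(cc1OCc7ccccc7)O[C@@H](c1ccc(OCc7ccccc7)c(OCc7ccccc7)c1)[C@H](OCc7ccccc7)[C@@H]2c1c(OCc7ccccc7)cc(OCc7ccccc7)c2c1O[C@H](c1ccc(OCc7ccccc7)c(OCc7ccccc7)c1)[C@@H](OCc7ccccc7)C2 | intermediate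
15 | sodium 5-(benzyloxy)-2-formylphenolate | [Na+].[O-]c1cc(OCc2ccccc2)ccc1C=O | intermediate
16 | 6-lithio derivative of 14 (Li in place of Br) | [Li]c1cc2c(cc1OCc7ccccc7)O[C@@H](c1ccc(OCc7ccccc7)c(OCc7ccccc7)c1)[C@H](OCc7ccccc7)[C@@H]2c1c(OCc7ccccc7)cc(OCc7ccccc7)c2c1O[C@H](c1ccc(OCc7ccccc7)c(OCc7ccccc7)c1)[C@@H](OCc7ccccc7)C2 | intermediate
17 | carbinol A, 14 with CH(OH)[4-(benzyloxy)-2-hydroxyphenyl] in place of Br; both carbinol epimers | OC(c1ccc(OCc7ccccc7)cc1O)c1cc2c(cc1OCc7ccccc7)O[C@@H](c1ccc(OCc7ccccc7)c(OCc7ccccc7)c1)[C@H](OCc7ccccc7)[C@@H]2c1c(OCc7ccccc7)cc(OCc7ccccc7)c2c1O[C@H](c1ccc(OCc7ccccc7)c(OCc7ccccc7)c1)[C@@H](OCc7ccccc7)C2 | intermediate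
18 | o-quinone methide A, (6E)-3-(benzyloxy)-6-(arylmethylidene)cyclohexa-2,4-dien-1-one with aryl = C6 of the upper unit of the dimer | O=C1C=C(OCc7ccccc7)C=C/C1=C\c1cc2c(cc1OCc7ccccc7)O[C@@H](c1ccc(OCc7ccccc7)c(OCc7ccccc7)c1)[C@H](OCc7ccccc7)[C@@H]2c1c(OCc7ccccc7)cc(OCc7ccccc7)c2c1O[C@H](c1ccc(OCc7ccccc7)c(OCc7ccccc7)c1)[C@@H](OCc7ccccc7)C2 | intermediate
19 | lactol A, top unit a (3R)-3,7-bis(benzyloxy)-3,4-cis-chroman-2-ol joined through C4 to C6 of the middle unit; both anomers | c7ccccc7COc1ccc2c(c1)OC(O)[C@H](OCc7ccccc7)[C@@H]2c1cc2c(cc1OCc7ccccc7)O[C@@H](c1ccc(OCc7ccccc7)c(OCc7ccccc7)c1)[C@H](OCc7ccccc7)[C@@H]2c1c(OCc7ccccc7)cc(OCc7ccccc7)c2c1O[C@H](c1ccc(OCc7ccccc7)c(OCc7ccccc7)c1)[C@@H](OCc7ccccc7)C2 | intermediate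
20 | trimer, 3,7,3′,4′-tetra-O-benzyl-ent-fisetinidol-(4α→6)-3,7,3′,4′-tetra-O-benzyl-ent-fisetinidol-(4α→8)-3,5,7,3′,4′-penta-O-benzylcatechin | c7ccccc7COc1ccc2c(c1)O[C@@H](c1ccc(OCc7ccccc7)c(OCc7ccccc7)c1)[C@H](OCc7ccccc7)[C@@H]2c1cc2c(cc1OCc7ccccc7)O[C@@H](c1ccc(OCc7ccccc7)c(OCc7ccccc7)c1)[C@H](OCc7ccccc7)[C@@H]2c1c(OCc7ccccc7)cc(OCc7ccccc7)c2c1O[C@H](c1ccc(OCc7ccccc7)c(OCc7ccccc7)c1)[C@@H](OCc7ccccc7)C2 | intermediate
21 | 6-bromo trimer (Br at C6 of the catechin unit of 20) | c7ccccc7COc1ccc2c(c1)O[C@@H](c1ccc(OCc7ccccc7)c(OCc7ccccc7)c1)[C@H](OCc7ccccc7)[C@@H]2c1cc2c(cc1OCc7ccccc7)O[C@@H](c1ccc(OCc7ccccc7)c(OCc7ccccc7)c1)[C@H](OCc7ccccc7)[C@@H]2c1c(OCc7ccccc7)c(Br)c(OCc7ccccc7)c2c1O[C@H](c1ccc(OCc7ccccc7)c(OCc7ccccc7)c1)[C@@H](OCc7ccccc7)C2 | intermediate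
22 | 6-lithio trimer (Li in place of Br in 21) | c7ccccc7COc1ccc2c(c1)O[C@@H](c1ccc(OCc7ccccc7)c(OCc7ccccc7)c1)[C@H](OCc7ccccc7)[C@@H]2c1cc2c(cc1OCc7ccccc7)O[C@@H](c1ccc(OCc7ccccc7)c(OCc7ccccc7)c1)[C@H](OCc7ccccc7)[C@@H]2c1c(OCc7ccccc7)c([Li])c(OCc7ccccc7)c2c1O[C@H](c1ccc(OCc7ccccc7)c(OCc7ccccc7)c1)[C@@H](OCc7ccccc7)C2 | intermediate
23 | carbinol D, 20 carrying CH(OH)[4-(benzyloxy)-2-hydroxyphenyl] at C6 of the catechin unit; both carbinol epimers | c7ccccc7COc1ccc2c(c1)O[C@@H](c1ccc(OCc7ccccc7)c(OCc7ccccc7)c1)[C@H](OCc7ccccc7)[C@@H]2c1cc2c(cc1OCc7ccccc7)O[C@@H](c1ccc(OCc7ccccc7)c(OCc7ccccc7)c1)[C@H](OCc7ccccc7)[C@@H]2c1c(OCc7ccccc7)c(C(O)c3ccc(OCc7ccccc7)cc3O)c(OCc7ccccc7)c2c1O[C@H](c1ccc(OCc7ccccc7)c(OCc7ccccc7)c1)[C@@H](OCc7ccccc7)C2 | intermediate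
24 | o-quinone methide D, (6E)-3-(benzyloxy)-6-(arylmethylidene)cyclohexa-2,4-dien-1-one with aryl = C6 of the catechin unit of 20 | c7ccccc7COc1ccc2c(c1)O[C@@H](c1ccc(OCc7ccccc7)c(OCc7ccccc7)c1)[C@H](OCc7ccccc7)[C@@H]2c1cc2c(cc1OCc7ccccc7)O[C@@H](c1ccc(OCc7ccccc7)c(OCc7ccccc7)c1)[C@H](OCc7ccccc7)[C@@H]2c1c(OCc7ccccc7)c(\C=C3/C=CC(OCc7ccccc7)=CC3=O)c(OCc7ccccc7)c2c1O[C@H](c1ccc(OCc7ccccc7)c(OCc7ccccc7)c1)[C@@H](OCc7ccccc7)C2 | intermediate
25 | lactol D, 20 carrying at C6 of the catechin unit a (3R,4S)-3,7-bis(benzyloxy)-2-hydroxychroman-4-yl group; 3,4-cis; both anomers | c7ccccc7COc1ccc2c(c1)O[C@@H](c1ccc(OCc7ccccc7)c(OCc7ccccc7)c1)[C@H](OCc7ccccc7)[C@@H]2c1cc2c(cc1OCc7ccccc7)O[C@@H](c1ccc(OCc7ccccc7)c(OCc7ccccc7)c1)[C@H](OCc7ccccc7)[C@@H]2c1c(OCc7ccccc7)c([C@@H]2c3ccc(OCc7ccccc7)cc3OC(O)[C@@H]2OCc7ccccc7)c(OCc7ccccc7)c2c1O[C@H](c1ccc(OCc7ccccc7)c(OCc7ccccc7)c1)[C@@H](OCc7ccccc7)C2 | intermediate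
26 | heptadeca-O-benzyl tetramer (per-O-benzyl ether of 27) | c7ccccc7COc1ccc2c(c1)O[C@@H](c1ccc(OCc7ccccc7)c(OCc7ccccc7)c1)[C@H](OCc7ccccc7)[C@@H]2c1cc2c(cc1OCc7ccccc7)O[C@@H](c1ccc(OCc7ccccc7)c(OCc7ccccc7)c1)[C@H](OCc7ccccc7)[C@@H]2c1c(OCc7ccccc7)c([C@@H]2c3ccc(OCc7ccccc7)cc3O[C@@H](c3ccc(OCc7ccccc7)c(OCc7ccccc7)c3)[C@@H]2OCc7ccccc7)c(OCc7ccccc7)c2c1O[C@H](c1ccc(OCc7ccccc7)c(OCc7ccccc7)c1)[C@@H](OCc7ccccc7)C2 | intermediate
27 | ent-fisetinidol-(4α→6)-ent-fisetinidol-(4α→8)-catechin-(6→4α)-ent-fisetinidol; upper units 2S,3R with 4-aryl cis to 3-OH, catechin unit 2R,3S | Oc1ccc2c(c1)O[C@@H](c1ccc(O)c(O)c1)[C@H](O)[C@@H]2c1cc2c(cc1O)O[C@@H](c1ccc(O)c(O)c1)[C@H](O)[C@@H]2c1c(O)c([C@@H]2c3ccc(O)cc3O[C@@H](c3ccc(O)c(O)c3)[C@@H]2O)c(O)c2c1O[C@H](c1ccc(O)c(O)c1)[C@@H](O)C2 | target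

**Count**

Total step count: 16. Longest linear sequence: 13 steps (1, 2, 5 to 7 and 9 to 16, from (+)-catechin); steps 3, 4 and 8 are one-step side branches.

**Steps most likely to fail**

1. Step 14 (key annulation). The enol may capture the quinone methide slowly, because the methide carbon carries a 2,6-dioxygenated aryl group. The cis selectivity may also erode, through an open stepwise transition state or by acid-mediated epimerisation at C3 of the lactol. The fallback sets out from 23 and comes back at 25. Carbinol 23 is treated with sodium 4-methylbenzenesulfinate in aqueous formic acid to give the benzylic sulfone F1. Cs2CO3 then releases quinone methide 24 from F1 under basic conditions. In the same flask the carbene from (5aS,10bR)-2-(2,4,6-trimethylphenyl)-5a,10b-dihydro-4H,6H-indeno[2,1-b][1,2,4]triazolo[4,3-d][1,4]oxazin-2-ium tetrafluoroborate (or its antipode, by the sense of induction) and i-Pr2NEt turn 2-(benzyloxy)acetyl chloride into an azolium enolate. Its endo oxa-Diels–Alder addition to 24, a reaction type known to give cis-3,4-disubstituted dihydrocoumarins, should give the cis-lactone F2. i-Bu2AlH in CH2Cl2 at −78 °C reduces F2 to lactol 25.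

2. Step 15 (C2 arylation at the most crowded junction). The C2 oxocarbenium ion may be intercepted by electron-rich ring positions of other substrate molecules, may lose the C3 proton to give the 4H-chromene enol ether, or may take up the aryl group slowly. The fallback sets out from 25 and comes back at 26. The Grignard reagent [3,4-bis(benzyloxy)phenyl]magnesium bromide F3 (from 4-bromo-1,2-bis(benzyloxy)benzene and Mg, THF) is added in excess to the open hydroxy-aldehyde tautomer of 25 to give the seco-diol F4 (free phenol, benzylic C2 carbinol as both epimers). Catalytic 4-methylbenzenesulfonic acid in CH2Cl2 then closes the ring by cyclodehydration through the 4′-benzyloxy-stabilised benzylic cation, which should favour the 2,3-trans flavan 26 whatever the C2 configuration of F4.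

3. Step 13 (lithiation and addition on the trimer). Bromine–lithium exchange may be incomplete or be followed by anionic side reactions (rearrangement of the ortho-lithiated benzyl ether, benzylic deprotonation), and the hindered aryllithium may add slowly to the phenolate-deactivated aldehyde. The fallback sets out from 20, bypasses 21, and comes back at 23. Vilsmeier–Haack formylation of 20 (POCl3, DMF, 0 → 60 °C; aq. NaOAc) at C6 of the catechin unit gives the 6-formyl trimer F5. The O,C-dilithio species lithium 5-(benzyloxy)-2-lithiophenolate F6 (from 2-bromo-5-(benzyloxy)phenol and 2 equiv n-BuLi, THF, −78 °C) is then added to F5 to give carbinol 23.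

Further compounds
F1 | step 14 | benzylic sulfone, 20 carrying CH(SO2C6H4CH3-4)[4-(benzyloxy)-2-hydroxyphenyl] at C6 of the catechin unit; both epimers at the sulfonyl-bearing carbon | c7ccccc7COc1ccc2c(c1)O[C@@H](c1ccc(OCc7ccccc7)c(OCc7ccccc7)c1)[C@H](OCc7ccccc7)[C@@H]2c1cc2c(cc1OCc7ccccc7)O[C@@H](c1ccc(OCc7ccccc7)c(OCc7ccccc7)c1)[C@H](OCc7ccccc7)[C@@H]2c1c(OCc7ccccc7)c(C(S(=O)(=O)c3ccc(C)cc3)c3ccc(OCc7ccccc7)cc3O)c(OCc7ccccc7)c2c1O[C@H](c1ccc(OCc7ccccc7)c(OCc7ccccc7)c1)[C@@H](OCc7ccccc7)C2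
F2 | step 14 | cis-lactone, 20 carrying at C6 of the catechin unit a (3R,4S)-3,7-bis(benzyloxy)-2-oxochroman-4-yl group | c7ccccc7COc1ccc2c(c1)O[C@@H](c1ccc(OCc7ccccc7)c(OCc7ccccc7)c1)[C@H](OCc7ccccc7)[C@@H]2c1cc2c(cc1OCc7ccccc7)O[C@@H](c1ccc(OCc7ccccc7)c(OCc7ccccc7)c1)[C@H](OCc7ccccc7)[C@@H]2c1c(OCc7ccccc7)c([C@@H]2c3ccc(OCc7ccccc7)cc3OC(=O)[C@@H]2OCc7ccccc7)c(OCc7ccccc7)c2c1O[C@H](c1ccc(OCc7ccccc7)c(OCc7ccccc7)c1)[C@@H](OCc7ccccc7)C2
F3 | step 15 | [3,4-bis(benzyloxy)phenyl]magnesium bromide | Br[Mg]c1ccc(OCc2ccccc2)c(OCc2ccccc2)c1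
F4 | step 15 | seco-diol, 20 carrying at C6 of the catechin unit the open chain CH[4-(benzyloxy)-2-hydroxyphenyl]–CH(OBn)–CH(OH)[3,4-bis(benzyloxy)phenyl]; C3 and C4 as in 25, both C2 epimers | c7ccccc7COc1ccc2c(c1)O[C@@H](c1ccc(OCc7ccccc7)c(OCc7ccccc7)c1)[C@H](OCc7ccccc7)[C@@H]2c1cc2c(cc1OCc7ccccc7)O[C@@H](c1ccc(OCc7ccccc7)c(OCc7ccccc7)c1)[C@H](OCc7ccccc7)[C@@H]2c1c(OCc7ccccc7)c([C@H](c3ccc(OCc7ccccc7)cc3O)[C@@H](OCc7ccccc7)C(O)c3ccc(OCc7ccccc7)c(OCc7ccccc7)c3)c(OCc7ccccc7)c2c1O[C@H](c1ccc(OCc7ccccc7)c(OCc7ccccc7)c1)[C@@H](OCc7ccccc7)C2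
F5 | step 13 | 6-formyl trimer (CHO at C6 of the catechin unit of 20) | c7ccccc7COc1ccc2c(c1)O[C@@H](c1ccc(OCc7ccccc7)c(OCc7ccccc7)c1)[C@H](OCc7ccccc7)[C@@H]2c1cc2c(cc1OCc7ccccc7)O[C@@H](c1ccc(OCc7ccccc7)c(OCc7ccccc7)c1)[C@H](OCc7ccccc7)[C@@H]2c1c(OCc7ccccc7)c(C=O)c(OCc7ccccc7)c2c1O[C@H](c1ccc(OCc7ccccc7)c(OCc7ccccc7)c1)[C@@H](OCc7ccccc7)C2
F6 | step 13 | lithium 5-(benzyloxy)-2-lithiophenolate | [Li]Oc1cc(OCc2ccccc2)ccc1[Li]
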